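**Retrosynthetic overview**

1. The target comes from aryl bromide 31 (C18–Br to C18–OH last), which comes from Wacker oxidation of macrocyclic alkene 30, itself made by ring-closing metathesis of diene amide 29; the 15-membered lactam ring is formed last.
2. 29 comes from aniline 23 and (S)-2-hydroxy-2-methylpent-4-enoic acid 27 (from (R)-lactic acid); C6/C7 come from γ-methoxyallylboration of (Z)-enal 19, and the (Z)-C8=C9 bond from Still–Gennari olefination of aldehyde 16.
3. The 8-membered benzoxocine ring is formed first, by intramolecular SNAr of the C11 alkoxide of 14 onto its o-fluoronitroarene; C10/C11 come from (Z)-crotylboration of α-methoxy aldehyde 13.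
4. 13 comes from Negishi coupling of aryl iodide 10 (from 4-bromo-1-fluoro-2-nitrobenzene 9) with alkyl iodide 8, which comes from iododecarboxylation of acid 7, made from cis-lactone 5.
5. Key step: asymmetric hydrogenation of 2-pyrone 3 (from 4,6-dimethyl-2-pyrone 1) destroys the pyrone π-system and sets C12 and C14 in one operation.

Assumptions: positions are numbered ansamycin-style (C1 amide carbonyl, C15 benzylic CH2, C16–C21 arene, O on C18 and C21, N on C20); the Ru–(S)-BINAP catalyst is taken to give (6S)-4, and the tartrate and pinene boron reagents to show their usual facial sense (the antipodal ligand or reagent is used otherwise).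

**Route**

Step 1
Reactants: 1 4,6-dimethyl-2H-pyran-2-one
Product: 2 4-methyl-2-oxo-2H-pyran-6-carbaldehyde
Conditions: SeO2, 1,4-dioxane, 100 °C
Reagents that add atoms: selenium dioxide, O=[Se]=O
Why: Riley oxidation; the ene/[2,3] sequence starts at the electron-rich C5=C6 enol double bond, whose only allylic C–H bonds are those of the 6-methyl group.

Step 2
Reactants: 2 4-methyl-2-oxo-2H-pyran-6-carbaldehyde
Product: 3 6-(dimethoxymethyl)-4-methyl-2H-pyran-2-one
Conditions: HC(OMe)3, TsOH (cat.), MeOH, 23 °C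
Reagents that add atoms: trimethyl orthoformate, COC(OC)OC
Why: Acid-catalysed acetalization masks the future C11 aldehyde against hydrogenation, base and organozinc chemistry.

Step 3
Reactants: 3 6-(dimethoxymethyl)-4-methyl-2H-pyran-2-one
Product: 5 (4S,6S)-6-(dimethoxymethyl)-4-methyloxan-2-one, via dihydropyranone 4 (not isolated)
Conditions: Ru(OAc)2[(S)-BINAP] (1 mol %), HBF4 (2 mol %), H2 (60 bar), MeOH, 60 °C; then 10% Pd/C, H2 (1 bar), 23 °C
Reagents that add atoms: none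
Why: Dearomative asymmetric hydrogenation of a 2-pyrone: the Ru–BINAP catalyst reduces the enol-ester-like C5=C6 bond enantioselectively (sets C6, the future C12), and Pd/C then adds H2 to the remaining enoate from the face opposite the C6 substituent, giving the cis lactone (sets C4, the future C14).

Step 4
Reactants: 5 (4S,6S)-6-(dimethoxymethyl)-4-methyloxan-2-one
Product: 7 (3S,5S)-5,6,6-trimethoxy-3-methylhexanoic acid, via methyl ester 6 (not isolated)
Conditions: KOH, MeI, DMSO, 23 °C; then LiOH, H2O; then HCl to pH 4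
Reagents that add atoms: iodomethane, CI; potassium hydroxide, [K+].[OH-]; lithium hydroxide, [Li+].[OH-]
Why: Lactone saponification followed by Williamson methylation caps the C12 alkoxide without touching the C–O stereocentre; the co-formed methyl ester is hydrolysed in the same pot.

Step 5
Reactants: 7 (3S,5S)-5,6,6-trimethoxy-3-methylhexanoic acid
Product: 8 (2S,4S)-5-iodo-1,1,2-trimethoxy-4-methylpentane
Conditions: PhI(OAc)2, I2, cyclohexane, hν, 60 °C
Reagents that add atoms: iodine, II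
Why: Suárez iododecarboxylation (Hunsdiecker type): the acyl hypoiodite loses CO2 and the primary radical is trapped by iodine faster than it can abstract hydrogen; the stereocentres are remote.

Step 6
Reactants: 9 4-bromo-1-fluoro-2-nitrobenzene
Product: 10 5-bromo-2-fluoro-1-iodo-3-nitrobenzene
Conditions: NIS, TfOH, 23 °C
Reagents that add atoms: N-iodosuccinimide, O=C1CCC(=O)N1I
Why: Electrophilic aromatic iodination with a superelectrophilic iodine source; the only C–H that is meta to the nitro group is also ortho to fluorine, so all directing effects converge on it.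

Step 7
Reactants: 8 (2S,4S)-5-iodo-1,1,2-trimethoxy-4-methylpentane; 10 5-bromo-2-fluoro-1-iodo-3-nitrobenzene
Product: 12 5-bromo-2-fluoro-3-nitro-1-[(2R,4S)-4,5,5-trimethoxy-2-methylpentyl]benzene, via alkylzinc iodide 11 (not isolated)
Conditions: Zn dust, LiCl, THF, 40 °C; then 10, Pd2(dba)3 (2 mol %), SPhos (8 mol %), THF, 23 °C
Reagents that add atoms: none
Why: Negishi coupling: zinc inserts into the primary C–I bond and the palladium catalyst couples at the aryl C–I bond in preference to C–Br, with the nitro group and activated fluoride tolerated (the C14 descriptor changes to R by priority only).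

Step 8
Reactants: 12 5-bromo-2-fluoro-3-nitro-1-[(2R,4S)-4,5,5-trimethoxy-2-methylpentyl]benzene
Product: 13 (2S,4R)-5-(5-bromo-2-fluoro-3-nitrophenyl)-2-methoxy-4-methylpentanal
Conditions: TFA, H2O, CH2Cl2, 0 °C
Reagents that add atoms: water, O
Why: Acetal hydrolysis under mild acid frees the α-methoxy aldehyde, which is used at once to avoid epimerisation.

Step 9
Reactants: 13 (2S,4R)-5-(5-bromo-2-fluoro-3-nitrophenyl)-2-methoxy-4-methylpentanal
Product: 14 (3S,4R,5S,7R)-8-(5-bromo-2-fluoro-3-nitrophenyl)-5-methoxy-3,7-dimethyloct-1-en-4-ol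
Conditions: (S,S)-diisopropyl tartrate (Z)-crotylboronate, 4 Å molecular sieves, toluene, −78 °C; then H2O
Reagents that add atoms: diisopropyl (4S,5S)-2-[(2Z)-but-2-en-1-yl]-1,3,2-dioxaborolane-4,5-dicarboxylate, C/C=C\CB1O[C@H](C(=O)OC(C)C)[C@@H](C(=O)OC(C)C)O1
Why: Roush crotylboration: the closed chair transition state of the (Z)-reagent gives the C10/C11 syn pair, and the (S,S)-tartrate is matched with the Cornforth/Felkin preference of the α-methoxy aldehyde, placing the new C11–OH anti to the C12–OMe.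

Step 10
Reactants: 14 (3S,4R,5S,7R)-8-(5-bromo-2-fluoro-3-nitrophenyl)-5-methoxy-3,7-dimethyloct-1-en-4-ol
Product: 15 (2R,3S,5R)-8-bromo-2-[(2S)-but-3-en-2-yl]-3-methoxy-5-methyl-10-nitro-3,4,5,6-tetrahydro-2H-1-benzoxocine
Conditions: KN(SiMe3)2, THF (0.005 M), −20 → 23 °C
Reagents that add atoms: none
Why: Intramolecular SNAr through a Meisenheimer complex: the C11 alkoxide displaces the fluoride activated by the ortho nitro group; the C11–O bond is not broken, so its configuration is retained, and high dilution favours closure of the 8-membered ring.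

Step 11
Reactants: 15 (2R,3S,5R)-8-bromo-2-[(2S)-but-3-en-2-yl]-3-methoxy-5-methyl-10-nitro-3,4,5,6-tetrahydro-2H-1-benzoxocine
Product: 16 (2R)-2-[(2R,3S,5R)-8-bromo-3-methoxy-5-methyl-10-nitro-3,4,5,6-tetrahydro-2H-1-benzoxocin-2-yl]propanal
Conditions: O3, CH2Cl2, −78 °C; then PPh3
Reagents that add atoms: ozone, [O-][O+]=O
Why: Ozonolysis with reductive work-up cleaves the only alkene; the electron-poor nitroarene is inert, and the neutral work-up spares the C10 stereocentre.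

Step 12
Reactants: 16 (2R)-2-[(2R,3S,5R)-8-bromo-3-methoxy-5-methyl-10-nitro-3,4,5,6-tetrahydro-2H-1-benzoxocin-2-yl]propanal
Product: 17 methyl (2Z,4S)-4-[(2R,3S,5R)-8-bromo-3-methoxy-5-methyl-10-nitro-3,4,5,6-tetrahydro-2H-1-benzoxocin-2-yl]-2-methylpent-2-enoate
Conditions: (CF3CH2O)2P(O)CH(CH3)CO2CH3, KN(SiMe3)2, 18-crown-6, THF, −78 °C
Reagents that add atoms: methyl 2-[bis(2,2,2-trifluoroethoxy)phosphoryl]propanoate, COC(=O)C(C)P(=O)(OCC(F)(F)F)OCC(F)(F)F
Why: Still–Gennari olefination: fast, irreversible collapse of the erythro adduct of the trifluoroethyl phosphonate gives the (Z)-trisubstituted enoate (C10 cis to C7), and the weakly basic anion at −78 °C avoids β-elimination of the aryloxide.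

Step 13
Reactants: 17 methyl (2Z,4S)-4-[(2R,3S,5R)-8-bromo-3-methoxy-5-methyl-10-nitro-3,4,5,6-tetrahydro-2H-1-benzoxocin-2-yl]-2-methylpent-2-enoate
Product: 18 (2Z,4S)-4-[(2R,3S,5R)-8-bromo-3-methoxy-5-methyl-10-nitro-3,4,5,6-tetrahydro-2H-1-benzoxocin-2-yl]-2-methylpent-2-en-1-ol
Conditions: i-Bu2AlH, CH2Cl2, −78 °C; then H2O
Reagents that add atoms: none
Why: 1,2-Reduction of the enoate by i-Bu2AlH at −78 °C is much faster than attack on the aryl nitro group and leaves the alkene geometry untouched.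

Step 14
Reactants: 18 (2Z,4S)-4-[(2R,3S,5R)-8-bromo-3-methoxy-5-methyl-10-nitro-3,4,5,6-tetrahydro-2H-1-benzoxocin-2-yl]-2-methylpent-2-en-1-ol
Product: 19 (2Z,4S)-4-[(2R,3S,5R)-8-bromo-3-methoxy-5-methyl-10-nitro-3,4,5,6-tetrahydro-2H-1-benzoxocin-2-yl]-2-methylpent-2-enal
Conditions: MnO2, CH2Cl2, 23 °C
Reagents that add atoms: none
Why: Neutral allylic oxidation with MnO2 gives the (Z)-enal without acid or base that would isomerise it; it is used directly.

Step 15
Reactants: 19 (2Z,4S)-4-[(2R,3S,5R)-8-bromo-3-methoxy-5-methyl-10-nitro-3,4,5,6-tetrahydro-2H-1-benzoxocin-2-yl]-2-methylpent-2-enal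
Product: 20 (3S,4S,5Z,7S)-7-[(2R,3S,5R)-8-bromo-3-methoxy-5-methyl-10-nitro-3,4,5,6-tetrahydro-2H-1-benzoxocin-2-yl]-3-methoxy-5-methylocta-1,5-dien-4-ol
Conditions: allyl methyl ether, s-BuLi, THF, −78 °C; (+)-Ipc2BOMe; BF3·OEt2; then 19, −78 °C; then HOCH2CH2NH2
Reagents that add atoms: (Z)-(3-methoxyallyl)diisopinocampheylborane from (−)-α-pinene, made in the flask from allyl methyl ether, CO/C=C\CB([C@H]1C[C@H]2C[C@@H]([C@@H]1C)C2(C)C)[C@H]1C[C@H]2C[C@@H]([C@@H]1C)C2(C)C
Why: Brown γ-methoxyallylboration: the chair transition state of the (Z)-reagent gives the syn methoxy alcohol, and the isopinocampheyl groups control the aldehyde face, setting C6 and C7 (both S) by reagent control.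

Step 16
Reactants: 20 (3S,4S,5Z,7S)-7-[(2R,3S,5R)-8-bromo-3-methoxy-5-methyl-10-nitro-3,4,5,6-tetrahydro-2H-1-benzoxocin-2-yl]-3-methoxy-5-methylocta-1,5-dien-4-ol
Product: 22 (3S,4S,5Z,7S)-7-[(2R,3S,5R)-8-bromo-3-methoxy-5-methyl-10-nitro-3,4,5,6-tetrahydro-2H-1-benzoxocin-2-yl]-3-methoxy-5-methylocta-1,5-dien-4-yl carbamate, via N-trichloroacetyl carbamate 21 (not isolated)
Conditions: Cl3CC(O)NCO, CH2Cl2, 0 °C; then K2CO3 (cat.), MeOH, 0 °C
Reagents that add atoms: trichloroacetyl isocyanate, O=C=NC(=O)C(Cl)(Cl)Cl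
Why: Kočovský carbamoylation: the only free hydroxyl adds to the isocyanate and mild methanolysis removes the trichloroacetyl group; C7 is not touched.

Step 17
Reactants: 22 (3S,4S,5Z,7S)-7-[(2R,3S,5R)-8-bromo-3-methoxy-5-methyl-10-nitro-3,4,5,6-tetrahydro-2H-1-benzoxocin-2-yl]-3-methoxy-5-methylocta-1,5-dien-4-yl carbamate
Product: 23 (3S,4S,5Z,7S)-7-[(2R,3S,5R)-10-amino-8-bromo-3-methoxy-5-methyl-3,4,5,6-tetrahydro-2H-1-benzoxocin-2-yl]-3-methoxy-5-methylocta-1,5-dien-4-yl carbamate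
Conditions: Zn dust, AcOH, THF, 23 °C
Reagents that add atoms: none
Why: Dissolving-metal reduction of the nitro group to the aniline; the alkenes, aryl bromide and carbamate are inert to Zn/AcOH.

Step 18
Reactants: 24 (R)-lactic acid
Product: 25 (2R,5R)-2-tert-butyl-5-methyl-1,3-dioxolan-4-one
Conditions: t-BuCHO, TsOH (cat.), pentane, reflux (Dean–Stark)
Reagents that add atoms: pivalaldehyde, CC(C)(C)C=O
Why: Seebach acetalization; the cis dioxolanone is the thermodynamic product and stores the lactic acid chirality at the acetal carbon.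

Step 19
Reactants: 25 (2R,5R)-2-tert-butyl-5-methyl-1,3-dioxolan-4-one
Product: 26 (2R,5S)-2-tert-butyl-5-methyl-5-(prop-2-en-1-yl)-1,3-dioxolan-4-one
Conditions: LiN(i-Pr)2, THF, −78 °C; then allyl bromide
Reagents that add atoms: allyl bromide, C=CCBr
Why: Self-regeneration of stereocentres: the enolate is alkylated anti to the tert-butyl group, so allyl replaces H with retention and sets the future C2 quaternary centre.

Step 20
Reactants: 26 (2R,5S)-2-tert-butyl-5-methyl-5-(prop-2-en-1-yl)-1,3-dioxolan-4-one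
Product: 27 (2S)-2-hydroxy-2-methylpent-4-enoic acid
Conditions: aqueous HCl, THF, 60 °C
Reagents that add atoms: water, O
Why: Acid hydrolysis of the acylal releases the α-hydroxy acid; the quaternary centre cannot epimerise.

Step 21
Reactants: 23 (3S,4S,5Z,7S)-7-[(2R,3S,5R)-10-amino-8-bromo-3-methoxy-5-methyl-3,4,5,6-tetrahydro-2H-1-benzoxocin-2-yl]-3-methoxy-5-methylocta-1,5-dien-4-yl carbamate; 27 (2S)-2-hydroxy-2-methylpent-4-enoic acid
Product: 29 (2S)-N-[(2R,3S,5R)-8-bromo-2-{(2S,3Z,5S,6S)-5-(carbamoyloxy)-6-methoxy-4-methylocta-3,7-dien-2-yl}-3-methoxy-5-methyl-3,4,5,6-tetrahydro-2H-1-benzoxocin-10-yl]-2-hydroxy-2-methylpent-4-enamide, via acid chloride 28 (not isolated)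
Conditions: 27, SOCl2, DMAc, −15 °C; then 23, −15 → 23 °C
Reagents that add atoms: none
Why: Amide formation through the α-hydroxy acid chloride generated in DMAc (the method used for hindered 2-hydroxy-2-methyl anilides); only the aniline nitrogen is nucleophilic enough to be acylated.

Step 22
Reactants: 29 (2S)-N-[(2R,3S,5R)-8-bromo-2-{(2S,3Z,5S,6S)-5-(carbamoyloxy)-6-methoxy-4-methylocta-3,7-dien-2-yl}-3-methoxy-5-methyl-3,4,5,6-tetrahydro-2H-1-benzoxocin-10-yl]-2-hydroxy-2-methylpent-4-enamide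
Product: 30 (4E)-alkene macrolactam (target skeleton; C4=C5 double bond in place of the C4 ketone; Br at C18)
Conditions: second-generation Grubbs catalyst (10 mol %), toluene (0.001 M), 80 °C
Reagents that add atoms: none
Why: Ring-closing metathesis of the two terminal alkenes closes the 15-membered lactam; the (Z)-trisubstituted C8=C9 bond is inert, and the geometry of the new C4=C5 bond does not matter.

Step 23
Reactants: 30 (4E)-alkene macrolactam (target skeleton; C4=C5 double bond in place of the C4 ketone; Br at C18)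
Product: 31 18-bromo-18-deoxy analogue of the target
Conditions: Pd(OAc)2 (10 mol %), 1,4-benzoquinone, HBF4, DMA/MeCN/H2O, 23 °C
Reagents that add atoms: water, O
Why: Tsuji–Wacker oxidation of an internal alkene: water attacks the carbon distal to the inductively withdrawing allylic C6 methoxy group, which is also the less hindered one, so the ketone forms at C4; the trisubstituted alkene does not react.

Step 24
Reactants: 31 18-bromo-18-deoxy analogue of the target
Product: 33 CNP0122739.1 (target), via arylboronate 32 (not isolated)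
Conditions: Pd2(dba)3, XPhos, B2pin2, KOAc, 1,4-dioxane, 80 °C; then H2O2, pH 7 phosphate buffer, THF, 0 °C
Reagents that add atoms: hydrogen peroxide, OO
Why: Miyaura borylation of the unhindered aryl bromide followed by buffered oxidation of the C–B bond gives the phenol; the weak base and neutral oxidation spare the β-hydroxy/β-methoxy ketone and the allylic carbamate.

**Compound list**

1 | 4,6-dimethyl-2H-pyran-2-one | O=C1C=C(C)C=C(C)O1 | starting material
2 | 4-methyl-2-oxo-2H-pyran-6-carbaldehyde | O=CC1=CC(C)=CC(=O)O1 | intermediate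
3 | 6-(dimethoxymethyl)-4-methyl-2H-pyran-2-one | COC(OC)C1=CC(C)=CC(=O)O1 | intermediate
4 | (6S)-6-(dimethoxymethyl)-4-methyl-5,6-dihydro-2H-pyran-2-one | COC(OC)[C@@H]1CC(C)=CC(=O)O1 | intermediate
5 | (4S,6S)-6-(dimethoxymethyl)-4-methyloxan-2-one (cis) | COC(OC)[C@@H]1C[C@H](C)CC(=O)O1 | intermediate
6 | methyl (3S,5S)-5,6,6-trimethoxy-3-methylhexanoate | COC(OC)[C@@H](OC)C[C@H](C)CC(=O)OC | intermediate
7 | (3S,5S)-5,6,6-trimethoxy-3-methylhexanoic acid | COC(OC)[C@@H](OC)C[C@H](C)CC(=O)O | intermediate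
8 | (2S,4S)-5-iodo-1,1,2-trimethoxy-4-methylpentane | COC(OC)[C@@H](OC)C[C@H](C)CI | intermediate
9 | 4-bromo-1-fluoro-2-nitrobenzene | O=[N+]([O-])c1cc(Br)ccc1F | starting material
10 | 5-bromo-2-fluoro-1-iodo-3-nitrobenzene | O=[N+]([O-])c1cc(Br)cc(I)c1F | intermediate
11 | [(2S,4S)-4,5,5-trimethoxy-2-methylpentyl]zinc iodide | COC(OC)[C@@H](OC)C[C@H](C)C[Zn]I | intermediate
12 | 5-bromo-2-fluoro-3-nitro-1-[(2R,4S)-4,5,5-trimethoxy-2-methylpentyl]benzene | COC(OC)[C@@H](OC)C[C@H](C)Cc1cc(Br)cc([N+](=O)[O-])c1F | intermediate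
13 | (2S,4R)-5-(5-bromo-2-fluoro-3-nitrophenyl)-2-methoxy-4-methylpentanal | O=C[C@@H](OC)C[C@H](C)Cc1cc(Br)cc([N+](=O)[O-])c1F | intermediate
14 | (3S,4R,5S,7R)-8-(5-bromo-2-fluoro-3-nitrophenyl)-5-methoxy-3,7-dimethyloct-1-en-4-ol | C=C[C@H](C)[C@@H](O)[C@@H](OC)C[C@H](C)Cc1cc(Br)cc([N+](=O)[O-])c1F | intermediate
15 | (2R,3S,5R)-8-bromo-2-[(2S)-but-3-en-2-yl]-3-methoxy-5-methyl-10-nitro-3,4,5,6-tetrahydro-2H-1-benzoxocine | CO[C@H]1C[C@H](C)Cc2cc(Br)cc([N+](=O)[O-])c2O[C@@H]1[C@@H](C)C=C | intermediate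
16 | (2R)-2-[(2R,3S,5R)-8-bromo-3-methoxy-5-methyl-10-nitro-3,4,5,6-tetrahydro-2H-1-benzoxocin-2-yl]propanal | CO[C@H]1C[C@H](C)Cc2cc(Br)cc([N+](=O)[O-])c2O[C@@H]1[C@@H](C)C=O | intermediate
17 | methyl (2Z,4S)-4-[(2R,3S,5R)-8-bromo-3-methoxy-5-methyl-10-nitro-3,4,5,6-tetrahydro-2H-1-benzoxocin-2-yl]-2-methylpent-2-enoate | CO[C@H]1C[C@H](C)Cc2cc(Br)cc([N+](=O)[O-])c2O[C@@H]1[C@@H](C)/C=C(/C)C(=O)OC | intermediate
18 | (2Z,4S)-4-[(2R,3S,5R)-8-bromo-3-methoxy-5-methyl-10-nitro-3,4,5,6-tetrahydro-2H-1-benzoxocin-2-yl]-2-methylpent-2-en-1-ol | CO[C@H]1C[C@H](C)Cc2cc(Br)cc([N+](=O)[O-])c2O[C@@H]1[C@@H](C)/C=C(/C)CO | intermediate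
19 | (2Z,4S)-4-[(2R,3S,5R)-8-bromo-3-methoxy-5-methyl-10-nitro-3,4,5,6-tetrahydro-2H-1-benzoxocin-2-yl]-2-methylpent-2-enal | CO[C@H]1C[C@H](C)Cc2cc(Br)cc([N+](=O)[O-])c2O[C@@H]1[C@@H](C)/C=C(/C)C=O | intermediate
20 | (3S,4S,5Z,7S)-7-[(2R,3S,5R)-8-bromo-3-methoxy-5-methyl-10-nitro-3,4,5,6-tetrahydro-2H-1-benzoxocin-2-yl]-3-methoxy-5-methylocta-1,5-dien-4-ol | CO[C@H]1C[C@H](C)Cc2cc(Br)cc([N+](=O)[O-])c2O[C@@H]1[C@@H](C)/C=C(/C)[C@H](O)[C@@H](OC)C=C | intermediate
21 | N-(trichloroacetyl)carbamate of 20 at the C7 oxygen | CO[C@H]1C[C@H](C)Cc2cc(Br)cc([N+](=O)[O-])c2O[C@@H]1[C@@H](C)/C=C(/C)[C@H](OC(=O)NC(=O)C(Cl)(Cl)Cl)[C@@H](OC)C=C | intermediate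
22 | (3S,4S,5Z,7S)-7-[(2R,3S,5R)-8-bromo-3-methoxy-5-methyl-10-nitro-3,4,5,6-tetrahydro-2H-1-benzoxocin-2-yl]-3-methoxy-5-methylocta-1,5-dien-4-yl carbamate | CO[C@H]1C[C@H](C)Cc2cc(Br)cc([N+](=O)[O-])c2O[C@@H]1[C@@H](C)/C=C(/C)[C@H](OC(N)=O)[C@@H](OC)C=C | intermediate
23 | (3S,4S,5Z,7S)-7-[(2R,3S,5R)-10-amino-8-bromo-3-methoxy-5-methyl-3,4,5,6-tetrahydro-2H-1-benzoxocin-2-yl]-3-methoxy-5-methylocta-1,5-dien-4-yl carbamate | CO[C@H]1C[C@H](C)Cc2cc(Br)cc(N)c2O[C@@H]1[C@@H](C)/C=C(/C)[C@H](OC(N)=O)[C@@H](OC)C=C | intermediate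
24 | (R)-lactic acid | C[C@@H](O)C(=O)O | starting material
25 | (2R,5R)-2-tert-butyl-5-methyl-1,3-dioxolan-4-one | C[C@H]1O[C@@H](C(C)(C)C)OC1=O | intermediate
26 | (2R,5S)-2-tert-butyl-5-methyl-5-(prop-2-en-1-yl)-1,3-dioxolan-4-one | C=CC[C@]1(C)O[C@@H](C(C)(C)C)OC1=O | intermediate
27 | (2S)-2-hydroxy-2-methylpent-4-enoic acid | C=CC[C@](C)(O)C(=O)O | intermediate
28 | (2S)-2-hydroxy-2-methylpent-4-enoyl chloride | C=CC[C@](C)(O)C(Cl)=O | intermediate
29 | (2S)-N-[(2R,3S,5R)-8-bromo-2-{(2S,3Z,5S,6S)-5-(carbamoyloxy)-6-methoxy-4-methylocta-3,7-dien-2-yl}-3-methoxy-5-methyl-3,4,5,6-tetrahydro-2H-1-benzoxocin-10-yl]-2-hydroxy-2-methylpent-4-enamide | CO[C@H]1C[C@H](C)Cc2cc(Br)cc(NC(=O)[C@@](C)(O)CC=C)c2O[C@@H]1[C@@H](C)/C=C(/C)[C@H](OC(N)=O)[C@@H](OC)C=C | intermediate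
30 | (4E)-alkene macrolactam: target skeleton with a C4=C5 double bond in place of the C4 ketone and Br in place of OH at C18 | CO[C@H]1C[C@H](C)Cc2cc(Br)cc3c2O[C@@H]1[C@@H](C)/C=C(/C)[C@H](OC(N)=O)[C@@H](OC)/C=C/C[C@](C)(O)C(=O)N3 | intermediate
31 | 18-bromo-18-deoxy analogue of the target (C4 ketone in place) | CO[C@H]1C[C@H](C)Cc2cc(Br)cc3c2O[C@@H]1[C@@H](C)/C=C(/C)[C@H](OC(N)=O)[C@@H](OC)CC(=O)C[C@](C)(O)C(=O)N3 | intermediate
32 | 18-(4,4,5,5-tetramethyl-1,3,2-dioxaborolan-2-yl)-18-deoxy analogue of the target | CO[C@H]1C[C@H](C)Cc2cc(B4OC(C)(C)C(C)(C)O4)cc3c2O[C@@H]1[C@@H](C)/C=C(/C)[C@H](OC(N)=O)[C@@H](OC)CC(=O)C[C@](C)(O)C(=O)N3 | intermediate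
33 | CNP0122739.1: (2S,6S,7S,8Z,10S,11R,12S,14R) 15-membered lactam with the C11–O–C21 benzoxocine ether, C7 carbamate, C4 ketone and C18 phenol | CO[C@H]1C[C@H](C)Cc2cc(O)cc3c2O[C@@H]1[C@@H](C)/C=C(/C)[C@H](OC(N)=O)[C@@H](OC)CC(=O)C[C@](C)(O)C(=O)N3 | target

**Step count and fallbacks**

Total step count: 24. Longest linear sequence: 20 steps (steps 1–5, 7–17 and 21–24).

The three steps most likely to fail are step 3, step 10 and step 23.

Step 3 may give low ee or stall on a pyrone that carries an acetal at C6. The fallback sets out from 3 and sets the carbinol centre on an open-chain ketone instead. Methanolysis of 3 (NaOMe, MeOH) opens the ring to methyl (2Z)-6,6-dimethoxy-3-methyl-5-oxohex-2-enoate F1. Noyori transfer hydrogenation of its α,α-dimethoxy ketone (RuCl(p-cymene)[(S,S)-TsDPEN], HCO2H/NEt3) gives methyl (2Z,5S)-5-hydroxy-6,6-dimethoxy-3-methylhex-2-enoate F2. This lactonises (TsOH cat.) to 4, where the route is rejoined, and Pd/C with H2 then gives 5 as in step 3.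

Step 10 may fail because an 8-membered ring must close faster than intermolecular substitution. The fallback sets out from 12 and reverses the roles of the partners, so that a nitrophenol attacks an activated alcohol. Hydrolysis of the activated fluoride (KOH, DMSO/H2O) gives 4-bromo-2-nitro-6-[(2R,4S)-4,5,5-trimethoxy-2-methylpentyl]phenol F3. Acetal cleavage (TFA, H2O) gives (2S,4R)-5-(5-bromo-2-hydroxy-3-nitrophenyl)-2-methoxy-4-methylpentanal F4. Crotylation with the (R,R)-diisopropyl tartrate (E)-crotylboronate gives the C11 epimer, (3S,4S,5S,7R)-8-(5-bromo-2-hydroxy-3-nitrophenyl)-5-methoxy-3,7-dimethyloct-1-en-4-ol F5. Intramolecular Mitsunobu etherification (PPh3, DIAD, toluene, high dilution) inverts C11 and comes back to the route at 15.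

Step 23 may give the C5 ketone or a mixture if the macrocycle overrides the bias of the allylic methoxy group. The fallback sets out from 22 and fixes the oxygen on C4 by a 5-exo ring closure instead. Cross-metathesis of 22 with acid 27 (second-generation Grubbs catalyst) gives (2S,4E,6S,7S,8Z,10S)-10-[(2R,3S,5R)-8-bromo-3-methoxy-5-methyl-10-nitro-3,4,5,6-tetrahydro-2H-1-benzoxocin-2-yl]-7-(carbamoyloxy)-2-hydroxy-6-methoxy-2,8-dimethylundeca-4,8-dienoic acid F6. Mercuriolactonisation and demercuration (Hg(OAc)2; then NaBH4) give the nitro γ-lactone F7 (carboxyl oxygen on C4, C4 epimers). Zn/AcOH reduces the nitro group to the amino γ-lactone F8. Intramolecular aminolysis of the lactone by the aniline (AlMe3, CH2Cl2, high dilution) gives the 4-hydroxy macrolactam F9. Dess–Martin oxidation comes back to the route at 31.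

**Further compounds**

F1 | step 3 | methyl (2Z)-6,6-dimethoxy-3-methyl-5-oxohex-2-enoate | COC(=O)/C=C(C)\CC(=O)C(OC)OC
F2 | step 3 | methyl (2Z,5S)-5-hydroxy-6,6-dimethoxy-3-methylhex-2-enoate | COC(=O)/C=C(C)\C[C@H](O)C(OC)OC
F3 | step 10 | 4-bromo-2-nitro-6-[(2R,4S)-4,5,5-trimethoxy-2-methylpentyl]phenol | COC(OC)[C@@H](OC)C[C@H](C)Cc1cc(Br)cc([N+](=O)[O-])c1O
F4 | step 10 | (2S,4R)-5-(5-bromo-2-hydroxy-3-nitrophenyl)-2-methoxy-4-methylpentanal | O=C[C@@H](OC)C[C@H](C)Cc1cc(Br)cc([N+](=O)[O-])c1O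
F5 | step 10 | (3S,4S,5S,7R)-8-(5-bromo-2-hydroxy-3-nitrophenyl)-5-methoxy-3,7-dimethyloct-1-en-4-ol | C=C[C@H](C)[C@H](O)[C@@H](OC)C[C@H](C)Cc1cc(Br)cc([N+](=O)[O-])c1O
F6 | step 23 | (2S,4E,6S,7S,8Z,10S)-10-[(2R,3S,5R)-8-bromo-3-methoxy-5-methyl-10-nitro-3,4,5,6-tetrahydro-2H-1-benzoxocin-2-yl]-7-(carbamoyloxy)-2-hydroxy-6-methoxy-2,8-dimethylundeca-4,8-dienoic acid | CO[C@H]1C[C@H](C)Cc2cc(Br)cc([N+](=O)[O-])c2O[C@@H]1[C@@H](C)/C=C(/C)[C@H](OC(N)=O)[C@@H](OC)/C=C/C[C@](C)(O)C(=O)O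
F7 | step 23 | nitro γ-lactone: C1 carboxyl oxygen bonded to C4 (C4 epimers), C5 as CH2 | CO[C@H]1C[C@H](C)Cc2cc(Br)cc([N+](=O)[O-])c2O[C@@H]1[C@@H](C)/C=C(/C)[C@H](OC(N)=O)[C@@H](OC)CC3C[C@](C)(O)C(=O)O3
F8 | step 23 | amino γ-lactone: F7 with NH2 in place of NO2 | CO[C@H]1C[C@H](C)Cc2cc(Br)cc(N)c2O[C@@H]1[C@@H](C)/C=C(/C)[C@H](OC(N)=O)[C@@H](OC)CC3C[C@](C)(O)C(=O)O3
F9 | step 23 | 4-hydroxy macrolactam: 31 with C4–OH (C4 epimers) in place of the C4 ketone | CO[C@H]1C[C@H](C)Cc2cc(Br)cc3c2O[C@@H]1[C@@H](C)/C=C(/C)[C@H](OC(N)=O)[C@@H](OC)CC(O)C[C@](C)(O)C(=O)N3
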